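The numbers come from no measurement; the flask was simulated.

At early times in the flask G dissolved into D while L passed into Q, and to decide what to change for the next run I asked how D divides between its two exits.

    L ⇌ Q, rate k1*(csat - [Q]) (k1 = 0.00136 min⁻¹, csat = 32 mM)
    G ⇌ D, rate k2*(cs2 - [D]) while solid is left; crystals form when [D] > cs2 (cs2 = 0.11 M, k2 = 8.91 × 10⁻⁴ min⁻¹)
    Q ⇌ Z (K3 = 3.0, k3 = 9.61 × 10⁻⁴ min⁻¹)
    Q → J (k4 = 3.90 × 10⁻⁴ min⁻¹)
    D + Q → D.Q (k5 = 0.0456 M⁻¹ min⁻¹)
    D → E (k6 = 8.10 × 10⁻⁴ min⁻¹)

G 0.12 M; L 32 mM (held); time 2.5 d

- south: doubling the solubility in step 2, all else as stated
- east: doubling the transfer coefficient of step 1, all else as stated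
- south-east: doubling the saturation concentration of L, all else as stated
- west: doubling the dissolution coefficient of step 2, all else as stated

- solid, in amounts per volume of the solution: G
- at the start none of Q is dissolved
- at the start none of G is in solution
- run time (flask): 2.5 d

1. the D.Q standing at 2.5 d, as a percentage of the G charged
2. the change that raises the amount of D.Q at 2.5 d, in percent of the G charged most ("none" if none brings more than 2 percentage points) (south / east / south-east / west / none)
3. amount of D.Q at 2.5 d, in percent of the G charged, after south-east

D goes to D.Q at a rate proportional to Q, and to E at a rate that does not depend on Q. The two rates are equal at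

Q× = 8.10 × 10⁻⁴ min⁻¹ / 0.0456 M⁻¹ min⁻¹ = 17.8 mM,

which I called the crossover concentration of Q. The selectivity, the share of D going to D.Q at a given moment, is then Q/(Q + Q×), and the ratio of the two rates at that moment is Q/Q×. This carries over to the standing amounts of D.Q and E, as a rough guide, while Q stays level.

For the level of Q I first set dissolving against the loss to E, which put D near 57.6 mM. I then set the feed from L against the losses of Q, leaving out the return from Z. The resulting shares were:

as charged: Q 8.15 mM, share 31.5%
south-east: share 47.9%
east: share 42.2%
west: share 28.5%
south: share 23.5%

I chose south-east, because its share was the greatest, and I left the solid side alone, because both of its changes lowered the share.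

The forecast gave 37% (33% to 41%), south-east as the best change, and 55% (50% to 60%) after it, holding that “Doubling csat doubles the Q supply without adding any loss term”. My shares stood lower than its yields, though the choice was the same.

The simulation gave 36.1%, and 54.6% after south-east. The changes moved the yield by 18 percentage points for south-east, 11 points for east, −2.3 points for west and −3 points for south.

In the flask Q read 0.0100 M at 1.25 d, less than Q×, and 0.0170 M at 2.50 d, still less. At the earlier reading, with Q level since the 0.0102 M of 0.625 d, E stood at 41.5% of the G charged, and E times Q/Q× came to 23.3% against a D.Q of 22.8%. At 2.50 d, after Q had risen, the rate ratio no longer gave the amounts: the same product came to 58.4% against a D.Q of 36.1%.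

The same flask read at 25 h held Q at 0.0100 M and E at 32.5%, and E times Q/Q× gave 18.3% of D.Q. The computed D.Q there was 17.8%.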